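**Retrosynthetic overview**

1. The target is a cis-fused bicycle of ring B (γ-lactone: C1(=O), C2, C3, C4, O) and ring A (tetrahydrofuran: O, C3, C4, C5, C6); C6 carries CH3 and the chain C1′–C10′(Ph). Enabling feature: the ring-A oxygen links C6 to C3, so C6 is a ketal-level carbon that can become a tertiary oxocarbenium ion held inside the bicycle, and C3 is the β-carbon of a ring-B butenolide.
2. Last disconnection: C1′≡C2′ to CH2–CH2 (hydrogenation). Key disconnection C6–C1′: C16 alkynylstannane plus ring-A oxocarbenium ion; in the same flask this ion is traced back through O–C3 (oxa-Michael) and O–C6 (hemiketal) to a monocyclic keto-butenolide with C4 as its only stereocentre.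
3. Keto-butenolide from a terminal alkyne (hydration); butenolide C1–C2=C3 from an α-hydroxy aldehyde and Ph3P=C=C=O; C5–C6 from acetylide opening of (S)-2-methylglycidol (C4 from the chiral pool); chain from (8-bromooctyl)benzene and acetylide.
4. Ring order: ring B (step 3), then ring A (step 7). C3 follows from the obligatory cis 5,5-fusion; C6 from inside attack on the oxocarbenium ion, syn to the lactone oxygen and anti to the C4 methyl. No protecting groups.

Key step: step 7

Remark on the chemistry: ketal 12 is a mixture of C6 epimers, which is of no consequence because both ionize to the same cation 13; atom numbers are those of the lactone skeleton (C1–C6, chain C1′–C10′).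

**Route**

Step 1
Reactants: 1 (S)-2-methylglycidol
Product: 2 (R)-2-methylpent-4-yne-1,2-diol
Conditions: LiC≡CH·H2NCH2CH2NH2 (3 equiv), DMSO, 0 °C → rt; then H2O
Reagents that add atoms: lithium acetylide–ethylenediamine complex, [Li]C#C.NCCN
Why: SN2 opening of the 2,2-disubstituted epoxide by acetylide takes place at the unhindered CH2 terminus, so the quaternary stereocentre (the later C4) is taken unchanged from the chiral pool (its descriptor changes from S to R only through the priority rules) and a Payne shift of the alkoxide would be degenerate.

Step 2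
Reactants: 2 (R)-2-methylpent-4-yne-1,2-diol
Product: 3 (R)-2-hydroxy-2-methylpent-4-ynal
Conditions: 2-iodoxybenzoic acid (IBX), EtOAc, 75 °C; filter, use crude
Reagents that add atoms: none
Why: 2-Iodoxybenzoic acid oxidizes the primary hydroxyl of a 1,2-diol to the aldehyde without glycol cleavage, the tertiary hydroxyl cannot be oxidized and the stereocentre bears no hydrogen that could be lost.

Step 3
Reactants: 3 (R)-2-hydroxy-2-methylpent-4-ynal
Product: 5 (R)-5-methyl-5-(prop-2-yn-1-yl)furan-2(5H)-one, via ester ylide 4 (not isolated)
Conditions: Ph3P=C=C=O, toluene, 90 °C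
Reagents that add atoms: (triphenylphosphoranylidene)ketene, O=C=C=P(c1ccccc1)(c1ccccc1)c1ccccc1
Why: Addition of the tertiary hydroxyl to the ketene of Ph3P=C=C=O gives the stabilized ester ylide, whose intramolecular Wittig reaction with the neighbouring aldehyde can only give the Z-configured five-membered butenolide, which closes ring B and locks the aldol-type C4 oxygen as an ester.

Step 4
Reactants: 5 (R)-5-methyl-5-(prop-2-yn-1-yl)furan-2(5H)-one
Product: 6 (R)-5-methyl-5-(2-oxopropyl)furan-2(5H)-one
Conditions: Ph3PAuNTf2 (2 mol %), 1,4-dioxane/H2O (10:1), 60 °C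
Reagents that add atoms: water, O
Why: Gold-catalysed Markovnikov hydration of the terminal alkyne gives the methyl ketone (C6 at its ketone oxidation level) under near-neutral conditions that spare the butenolide and the β-acyloxy ketone.

Step 5
Reactants: 7 (8-bromooctyl)benzene
Product: 8 10-phenyldec-1-yne
Conditions: LiC≡CH·H2NCH2CH2NH2, DMSO, 10 °C → rt
Reagents that add atoms: lithium acetylide–ethylenediamine complex, [Li]C#C.NCCN
Why: SN2 alkylation of acetylide by the primary bromide in DMSO adds the two carbons that become C1′ and C2′ and completes the sixteen-carbon side chain at the alkyne oxidation level.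

Step 6
Reactants: 8 10-phenyldec-1-yne
Product: 10 tributyl(10-phenyldec-1-yn-1-yl)stannane, via lithium acetylide 9 (not isolated)
Conditions: n-BuLi, THF, −78 °C; then Bu3SnCl, −78 °C → rt
Reagents that add atoms: tributyltin chloride, CCCC[Sn](Cl)(CCCC)CCCC
Why: Deprotonation of the terminal alkyne and stannylation of the lithium acetylide give an alkynylstannane, a neutral π-nucleophile that hands its alkynyl group to carbocations by ipso-substitution and leaves esters untouched.

Step 7
Reactants: 6 (R)-5-methyl-5-(2-oxopropyl)furan-2(5H)-one; 10 tributyl(10-phenyldec-1-yn-1-yl)stannane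
Product: 14 (3aR,5R,6aR)-5,6a-dimethyl-5-(10-phenyldec-1-yn-1-yl)tetrahydrofuro[3,2-b]furan-2(3H)-one, via methyl hemiketal 11 (not isolated), via bicyclic methyl ketal 12 (not isolated), via oxocarbenium triflate 13 (not isolated)
Conditions: MeOH, DBU (5 mol %), 0 °C, short contact time; AcOH (5 mol %), evaporate (toluene azeotrope); then 10 (1.5 equiv), TMSOTf (1.3 equiv), CH2Cl2, −78 → −40 °C; then Et3N, aq. NaHCO3
Reagents that add atoms: none
Why: Methoxide adds to the ketone to give hemiketal 11, whose alkoxide adds to C3 of the butenolide (hemiketalization/oxa-Michael cascade) and closes ring A as ketal 12, TMSOTf then ionizes 12 to the tertiary oxocarbenium ion 13, and the tin-bearing carbon of 10 attacks C6 by ipso-substitution, which forms the C6–C1′ bond. The closest known reaction types are the base-mediated hemiacetal/oxa-conjugate addition used to make syn-1,3-diols and the Lewis-acid C-glycosylation of furanosyl ketals with silicon or tin π-nucleophiles. Ring A closes in a 5-exo-trig oxa-Michael mode, and because a 5,5-ring fusion can only be cis, the new C3–O bond must form on the face of the C5 arm, so C3 (R) is set by C4. C6 is set by the bicycle: cation 13 should prefer the envelope with C4 as the flap, its lactone oxygen pseudoaxial and its methyl pseudoequatorial, and the nucleophile should attack inside this envelope, syn to the lactone oxygen and anti to the C4 methyl (inside-attack model for 3-oxygenated five-membered oxocarbenium ions), which places the chain cis to ring B as in the target. The step needs the ketone to react before the lactone in the first stage and the ketal before the lactone in the second; the first is secured because methoxide addition to the butenolide and the lactone is reversible and only the intramolecular 5-exo adduct accumulates, the second because only the ketal ionizes at −78 °C and a stannane does not add to esters. Proton loss from 13 to an enol ether is reversible under the acidic conditions and leads back to 13.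

Step 8
Reactants: 14 (3aR,5R,6aR)-5,6a-dimethyl-5-(10-phenyldec-1-yn-1-yl)tetrahydrofuro[3,2-b]furan-2(3H)-one
Product: 16 plakortolide ether, via Z-alkene 15 (not isolated)
Conditions: H2 (1 atm), PtO2 (5 mol %), EtOAc, rt
Reagents that add atoms: none
Why: Heterogeneous hydrogenation saturates the alkyne by way of the cis-alkene to the 10-phenyldecyl chain and so removes the oxidation level that served the key step, platinum in a neutral aprotic solvent being chosen to disfavour hydrogenolysis of the tertiary propargylic and allylic C6–O bond, and no stereocentre is touched.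

**Compound list**

1 | (S)-2-methylglycidol, (S)-(2-methyloxiran-2-yl)methanol | OC[C@@]1(C)CO1 | starting material
2 | (R)-2-methylpent-4-yne-1,2-diol | C#CC[C@@](C)(O)CO | intermediate
3 | (R)-2-hydroxy-2-methylpent-4-ynal | C#CC[C@@](C)(O)C=O | intermediate
4 | (R)-2-methyl-1-oxopent-4-yn-2-yl (triphenylphosphoranylidene)acetate (ester ylide) | C#CC[C@](C)(C=O)OC(=O)C=P(c1ccccc1)(c1ccccc1)c1ccccc1 | intermediate
5 | (R)-5-methyl-5-(prop-2-yn-1-yl)furan-2(5H)-one | C#CC[C@@]1(C)OC(=O)C=C1 | intermediate
6 | (R)-5-methyl-5-(2-oxopropyl)furan-2(5H)-one | CC(=O)C[C@@]1(C)OC(=O)C=C1 | intermediate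
7 | (8-bromooctyl)benzene | BrCCCCCCCCc1ccccc1 | starting material
8 | 10-phenyldec-1-yne | C#CCCCCCCCCc1ccccc1 | intermediate
9 | lithium 10-phenyldec-1-yn-1-ide | [Li]C#CCCCCCCCCc1ccccc1 | intermediate
10 | tributyl(10-phenyldec-1-yn-1-yl)stannane | CCCC[Sn](CCCC)(CCCC)C#CCCCCCCCCc1ccccc1 | intermediate
11 | (R)-5-(2-hydroxy-2-methoxypropyl)-5-methylfuran-2(5H)-one (methyl hemiketal, both epimers) | COC(C)(O)C[C@@]1(C)OC(=O)C=C1 | intermediate
12 | (3aR,6aR)-5-methoxy-5,6a-dimethyltetrahydrofuro[3,2-b]furan-2(3H)-one (both C5 epimers) | COC1(C)C[C@@]2(C)OC(=O)C[C@H]2O1 | intermediate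
13 | (3aR,6aR)-5,6a-dimethyl-2-oxo-3,3a,6,6a-tetrahydro-2H-furo[3,2-b]furan-4-ium trifluoromethanesulfonate | CC1=[O+][C@@H]2CC(=O)O[C@]2(C)C1.[O-]S(=O)(=O)C(F)(F)F | intermediate
14 | (3aR,5R,6aR)-5,6a-dimethyl-5-(10-phenyldec-1-yn-1-yl)tetrahydrofuro[3,2-b]furan-2(3H)-one | C[C@]1(C#CCCCCCCCCc2ccccc2)C[C@@]2(C)OC(=O)C[C@H]2O1 | intermediate
15 | (3aR,5R,6aR)-5,6a-dimethyl-5-[(Z)-10-phenyldec-1-en-1-yl]tetrahydrofuro[3,2-b]furan-2(3H)-one | C[C@]1(/C=C\CCCCCCCCc2ccccc2)C[C@@]2(C)OC(=O)C[C@H]2O1 | intermediate
16 | plakortolide ether, (3aR,5S,6aR)-5,6a-dimethyl-5-(10-phenyldecyl)tetrahydrofuro[3,2-b]furan-2(3H)-one | C[C@]1(CCCCCCCCCCc2ccccc2)C[C@@]2(C)OC(=O)C[C@H]2O1 | target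

**Step count and risks**

Total steps: 8. Longest linear sequence: 6 steps (1, 2, 3, 4, 7, 8); the chain branch (steps 5 and 6) joins at step 7.

Steps most likely to fail:

1. Step 7. In the basic first stage the ketone may enolize and then expel the C4 carboxylate (β-elimination that opens ring B) or add through carbon to the butenolide before the hemiketal closes ring A. In the second stage the cation may lose a proton faster than it is captured, or be captured on the face syn to the C4 methyl. Fallback, setting out from 6 and 8 and coming back at 14: the C6–C1′ bond is made by carbonyl addition and ring A is closed afterwards. Alkyne 8 is deprotonated to 9 as in step 6 and transmetalated with anhydrous CeCl3 (THF, −78 °C) to (10-phenyldec-1-yn-1-yl)cerium dichloride F1. This non-basic reagent should add to the ketone of 6 without enolizing it and give the tertiary propargylic alcohol (R)-5-(2-hydroxy-2-methyl-12-phenyldodec-3-yn-1-yl)-5-methylfuran-2(5H)-one F2 as a mixture of carbinol epimers. Catalytic DBU in CH2Cl2 should then close ring A by oxa-Michael addition of the tertiary alkoxide. This fallback gives up control at C6, so 14 must be separated by chromatography from its C5 epimer (3aR,5S,6aR)-5,6a-dimethyl-5-(10-phenyldec-1-yn-1-yl)tetrahydrofuro[3,2-b]furan-2(3H)-one F3 before step 8.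

2. Step 3. Acylation of the hindered tertiary hydroxyl by the ketene ylide may be slow, so that self-condensation or evaporative loss of the small α-hydroxy aldehyde competes. Fallback, setting out from 3 and coming back at 5: intermolecular Z-selective olefination followed by lactonization replaces the acylation/intramolecular Wittig sequence. Still–Gennari reaction of 3 with methyl bis(2,2,2-trifluoroethyl)phosphonoacetate (KN(SiMe3)2, 18-crown-6, THF, −78 °C) should give methyl (R,Z)-4-hydroxy-4-methylhept-2-en-6-ynoate F4, which should lactonize to 5 with catalytic p-toluenesulfonic acid in CH2Cl2.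

3. Step 8. Hydrogenolysis of the C6–O bond at the propargylic or allylic stage may open ring A, and prolonged exposure may begin to reduce the arene. Fallback, setting out from 14 and coming back at 16: metal-free hydrogen transfer from diimide F5, generated from p-toluenesulfonyl hydrazide and NaOAc in DME/H2O at reflux. Diimide should reduce the alkyne by way of 15 in two concerted steps and has no pathway for C–O cleavage.

Further compounds
F1 | step 7 | (10-phenyldec-1-yn-1-yl)cerium dichloride | Cl[Ce](Cl)C#CCCCCCCCCc1ccccc1
F2 | step 7 | (R)-5-(2-hydroxy-2-methyl-12-phenyldodec-3-yn-1-yl)-5-methylfuran-2(5H)-one (both carbinol epimers) | CC(O)(C#CCCCCCCCCc1ccccc1)C[C@@]1(C)OC(=O)C=C1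
F3 | step 7 | (3aR,5S,6aR)-5,6a-dimethyl-5-(10-phenyldec-1-yn-1-yl)tetrahydrofuro[3,2-b]furan-2(3H)-one | C[C@@]1(C#CCCCCCCCCc2ccccc2)C[C@@]2(C)OC(=O)C[C@H]2O1
F4 | step 3 | methyl (R,Z)-4-hydroxy-4-methylhept-2-en-6-ynoate | C#CC[C@@](C)(O)/C=C\C(=O)OC
F5 | step 8 | diimide | N=N
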